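**Plan**

1. Retrosynthetically the ring A silyl ether is cut last. The benzofuran is then opened at O1–C2 and at C3–C3a, which gives an ethynyl dihydrobenzofuran and ortho-iodinated dihydroconiferyl alcohol (from eugenol).
2. The alkyne goes back to the C5 aldehyde and the C3 hydroxymethyl group to a methyl ester. The dihydrofuran is then cut at O1–C2 and at C3–CO2Me.
3. Enabling feature: O1, C2, C3 and the CH2OH carbon of the dihydrobenzofuran ring are the phenol oxygen and the two alkene carbons of an (E)-2-hydroxystilbene plus one CO. The trans C2/C3 relation is what anti addition across the E alkene delivers.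
4. The stilbene comes from a Heck coupling of 5-iodovanillin with silylated 4-vinylguaiacol.
5. Forward order: stilbene, dihydrofuran ring by oxypalladation/methoxycarbonylation, reduction and benzylic re-oxidation, alkynylation, Sonogashira coupling with cycloisomerisation (benzofuran ring), desilylation.
6. Both stereocentres arise in the carbonylative cyclisation: C2 from ligand-controlled choice of the alkene face, C3 relative to it from anti addition and retentive CO insertion. The ester is reduced directly afterwards so that no later base meets an acidic C3–H.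

Key step: step 3

Assumption: the sense of induction of the bis(oxazoline) ligand in step 3 cannot be predicted with confidence; the enantiomer that favours the (2S,3S) ester is fixed in a first screen, and the route is written for it.

**Route**

Step 1
Reactants: 1 2-methoxy-4-vinylphenol (4-vinylguaiacol)
Product: 2 triisopropyl(2-methoxy-4-vinylphenoxy)silane
Conditions: TIPSCl, imidazole, DMF, 0 °C to rt
Reagents that add atoms: triisopropylsilyl chloride, CC(C)[Si](Cl)(C(C)C)C(C)C
Why: Imidazole-promoted silyl ether formation masks the ring A phenol with a group bulky enough to survive the amine and carbonate bases used later, yet removable by fluoride at the end.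

Step 2
Reactants: 2 triisopropyl(2-methoxy-4-vinylphenoxy)silane; 3 5-iodovanillin (4-hydroxy-3-iodo-5-methoxybenzaldehyde)
Product: 4 (E)-4-hydroxy-3-methoxy-5-{2-[3-methoxy-4-(triisopropylsilyloxy)phenyl]ethenyl}benzaldehyde
Conditions: Pd(OAc)2 (5 mol %), P(o-tol)3 (12 mol %), Et3N, DMF, 90 °C
Reagents that add atoms: none
Why: Heck reaction, in which zerovalent palladium adds oxidatively to the C–I bond, the styrene inserts syn at its unsubstituted carbon and syn beta-hydride elimination should give the E stilbene, free ortho-iodophenols being accepted partners.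

Step 3
Reactants: 4 (E)-4-hydroxy-3-methoxy-5-{2-[3-methoxy-4-(triisopropylsilyloxy)phenyl]ethenyl}benzaldehyde
Product: 5 methyl (2S,3S)-trans-5-formyl-7-methoxy-2-[3-methoxy-4-(triisopropylsilyloxy)phenyl]-2,3-dihydrobenzofuran-3-carboxylate
Conditions: Pd(OCOCF3)2 (10 mol %), chiral 2,2'-isopropylidenebis(4-tert-butyl-2-oxazoline) (12 mol %, the enantiomer that gives the 2S,3S ester), p-benzoquinone (2 equiv), CO (5 atm), MeOH/CH2Cl2 1:1, -20 to 0 °C
Reagents that add atoms: carbon monoxide, [C-]#[O+]; methanol, CO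
Why: Proposed new method: divalent palladium carrying the chiral bis(oxazoline) binds one face of the E alkene, the ring B phenol oxygen adds to the carbon next to ring A from the face opposite the metal (anti oxypalladation, helped by the para-silyloxy donor of ring A), and the benzylic C3–Pd bond inserts CO with retention before methanolysis releases the ester and zerovalent palladium, which p-benzoquinone returns to the divalent state. The closest known reaction type is the intramolecular alkoxycarbonylation of alkenyl alcohols and phenols catalysed by divalent palladium with bis(oxazoline) ligands, which so far closes exo rings, whereas 2-hydroxystilbenes under oxidative palladium conditions are known to end as 2-arylbenzofurans. The dihydrofuran closes in the 5-endo-trig mode, which is open to a nucleophile that attacks the coordinated alkene from outside the metal, and no other ring size competes because attack at C3 would give an oxetane. C2 is set by the ligand-controlled choice of alkene face and C3 follows from it, since anti addition across the E double bond and retentive insertion place ring A and the ester trans. The step needs CO insertion to beat beta-hydride elimination (C2–H lies syn to palladium), which CO pressure, low temperature and the eta-3 benzyl character of the C3–Pd bond should secure, and it needs regioselectivity, which the substrate secures because the phenol oxygen can reach only C2.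

Step 4
Reactants: 5 methyl (2S,3S)-trans-5-formyl-7-methoxy-2-[3-methoxy-4-(triisopropylsilyloxy)phenyl]-2,3-dihydrobenzofuran-3-carboxylate
Product: 6 (2S,3R)-3,5-bis(hydroxymethyl)-7-methoxy-2-[3-methoxy-4-(triisopropylsilyloxy)phenyl]-2,3-dihydrobenzofuran
Conditions: LiBH4, THF, 0 °C to rt; aq NH4Cl
Reagents that add atoms: none
Why: Hydride reduction by LiBH4 takes the aldehyde first (removing the acceptor that would assist base-induced opening of the dihydrofuran beside the ester) and then the ester, leaves the aryl silyl ether alone and touches neither stereocentre, the change of the C3 descriptor from S to R being one of priority only.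

Step 5
Reactants: 6 (2S,3R)-3,5-bis(hydroxymethyl)-7-methoxy-2-[3-methoxy-4-(triisopropylsilyloxy)phenyl]-2,3-dihydrobenzofuran
Product: 7 (2S,3R)-3-(hydroxymethyl)-7-methoxy-2-[3-methoxy-4-(triisopropylsilyloxy)phenyl]-2,3-dihydrobenzofuran-5-carbaldehyde
Conditions: activated MnO2 (excess), CH2Cl2, rt
Reagents that add atoms: none
Why: Chemoselective benzylic oxidation, since activated MnO2 oxidises the benzylic alcohol at C5 and should leave the saturated primary alcohol at C3 untouched.

Step 6
Reactants: 7 (2S,3R)-3-(hydroxymethyl)-7-methoxy-2-[3-methoxy-4-(triisopropylsilyloxy)phenyl]-2,3-dihydrobenzofuran-5-carbaldehyde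
Product: 8 {(2S,3R)-5-ethynyl-7-methoxy-2-[3-methoxy-4-(triisopropylsilyloxy)phenyl]-2,3-dihydrobenzofuran-3-yl}methanol
Conditions: dimethyl (1-diazo-2-oxopropyl)phosphonate, K2CO3, MeOH/THF, 0 °C to rt
Reagents that add atoms: dimethyl (1-diazo-2-oxopropyl)phosphonate, CC(=O)C(=[N+]=[N-])P(=O)(OC)OC
Why: Ohira–Bestmann alkynylation (Seyferth–Gilbert homologation), in which methanolysis frees the diazomethylphosphonate anion, addition to the aldehyde, phosphate elimination, loss of N2 and a 1,2-hydride shift give the terminal alkyne, while C3 no longer carries an acidifying group that the carbonate could exploit.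

Step 7
Reactants: 9 eugenol (4-allyl-2-methoxyphenol)
Product: 11 4-(3-hydroxypropyl)-2-methoxyphenol (dihydroconiferyl alcohol), via bis-borylated hydroboration adduct 10 (not isolated)
Conditions: 9-BBN (2.3 equiv), THF, 0 °C to rt; then aq NaOH, H2O2, 0 °C to rt
Reagents that add atoms: hydrogen peroxide, OO
Why: Hydroboration–oxidation, in which the bulky borane adds anti-Markovnikov to the terminal alkene (the phenol consuming one equivalent as a borinate) and alkaline peroxide replaces boron by hydroxyl with retention and hydrolyses the borinate.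

Step 8
Reactants: 11 4-(3-hydroxypropyl)-2-methoxyphenol
Product: 12 4-(3-hydroxypropyl)-2-iodo-6-methoxyphenol
Conditions: I2, NaHCO3, THF/H2O, 0 °C to rt
Reagents that add atoms: iodine, II
Why: Electrophilic aromatic iodination of the phenoxide, whose para position is blocked, should take place at the only free position ortho to the oxygen.

Step 9
Reactants: 8 {(2S,3R)-5-ethynyl-7-methoxy-2-[3-methoxy-4-(triisopropylsilyloxy)phenyl]-2,3-dihydrobenzofuran-3-yl}methanol; 12 4-(3-hydroxypropyl)-2-iodo-6-methoxyphenol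
Product: 14 3-{2-[(2S,3R)-3-(hydroxymethyl)-7-methoxy-2-[3-methoxy-4-(triisopropylsilyloxy)phenyl]-2,3-dihydrobenzofuran-5-yl]-7-methoxybenzofuran-5-yl}propan-1-ol, via 2-alkynylphenol 13 (not isolated)
Conditions: PdCl2(PPh3)2 (5 mol %), CuI (10 mol %), Et3N, degassed DMF, rt then 70 °C
Reagents that add atoms: none
Why: Sonogashira coupling gives the 2-alkynylphenol, which under the same palladium/copper/amine conditions at higher temperature undergoes 5-endo-dig cycloisomerisation to the 2-arylbenzofuran, a standard tandem for ortho-iodophenols that tolerates free alcohols.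

Step 10
Reactants: 14 3-{2-[(2S,3R)-3-(hydroxymethyl)-7-methoxy-2-[3-methoxy-4-(triisopropylsilyloxy)phenyl]-2,3-dihydrobenzofuran-5-yl]-7-methoxybenzofuran-5-yl}propan-1-ol
Product: 15 4-{(2S,3R)-3-(hydroxymethyl)-5-[5-(3-hydroxypropyl)-7-methoxybenzofuran-2-yl]-7-methoxy-2,3-dihydrobenzofuran-2-yl}-2-methoxyphenol (target)
Conditions: TBAF, AcOH (1:1), THF, 0 °C
Reagents that add atoms: none
Why: Fluoride-induced desilylation cleaves the aryl silyl ether, and the acetic acid buffer keeps the freed phenol protonated so that the para-hydroxybenzylic ether of the dihydrofuran and both stereocentres stay intact.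

**Compound list**

1 | 2-methoxy-4-vinylphenol | C=Cc1ccc(O)c(OC)c1 | starting material
2 | triisopropyl(2-methoxy-4-vinylphenoxy)silane | C=Cc1ccc(O[Si](C(C)C)(C(C)C)C(C)C)c(OC)c1 | intermediate
3 | 5-iodovanillin | COc1cc(C=O)cc(I)c1O | starting material
4 | (E)-4-hydroxy-3-methoxy-5-{2-[3-methoxy-4-(triisopropylsilyloxy)phenyl]ethenyl}benzaldehyde | COc1cc(/C=C/c2cc(C=O)cc(OC)c2O)ccc1O[Si](C(C)C)(C(C)C)C(C)C | intermediate
5 | methyl (2S,3S)-trans-5-formyl-7-methoxy-2-[3-methoxy-4-(triisopropylsilyloxy)phenyl]-2,3-dihydrobenzofuran-3-carboxylate | COc1cc([C@H]2Oc3c(OC)cc(C=O)cc3[C@@H]2C(=O)OC)ccc1O[Si](C(C)C)(C(C)C)C(C)C | intermediate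
6 | (2S,3R)-3,5-bis(hydroxymethyl)-7-methoxy-2-[3-methoxy-4-(triisopropylsilyloxy)phenyl]-2,3-dihydrobenzofuran | COc1cc([C@H]2Oc3c(OC)cc(CO)cc3[C@@H]2CO)ccc1O[Si](C(C)C)(C(C)C)C(C)C | intermediate
7 | (2S,3R)-3-(hydroxymethyl)-7-methoxy-2-[3-methoxy-4-(triisopropylsilyloxy)phenyl]-2,3-dihydrobenzofuran-5-carbaldehyde | COc1cc([C@H]2Oc3c(OC)cc(C=O)cc3[C@@H]2CO)ccc1O[Si](C(C)C)(C(C)C)C(C)C | intermediate
8 | {(2S,3R)-5-ethynyl-7-methoxy-2-[3-methoxy-4-(triisopropylsilyloxy)phenyl]-2,3-dihydrobenzofuran-3-yl}methanol | COc1cc([C@H]2Oc3c(OC)cc(C#C)cc3[C@@H]2CO)ccc1O[Si](C(C)C)(C(C)C)C(C)C | intermediate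
9 | eugenol | C=CCc1ccc(O)c(OC)c1 | starting material
10 | 9-{3-[4-(9-borabicyclo[3.3.1]nonan-9-yloxy)-3-methoxyphenyl]propyl}-9-borabicyclo[3.3.1]nonane | COc1cc(CCCB2C3CCCC2CCC3)ccc1OB1C2CCCC1CCC2 | intermediate
11 | 4-(3-hydroxypropyl)-2-methoxyphenol | COc1cc(CCCO)ccc1O | intermediate
12 | 4-(3-hydroxypropyl)-2-iodo-6-methoxyphenol | COc1cc(CCCO)cc(I)c1O | intermediate
13 | 2-({(2S,3R)-3-(hydroxymethyl)-7-methoxy-2-[3-methoxy-4-(triisopropylsilyloxy)phenyl]-2,3-dihydrobenzofuran-5-yl}ethynyl)-4-(3-hydroxypropyl)-6-methoxyphenol | COc1cc([C@H]2Oc3c(OC)cc(C#Cc4cc(CCCO)cc(OC)c4O)cc3[C@@H]2CO)ccc1O[Si](C(C)C)(C(C)C)C(C)C | intermediate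
14 | 3-{2-[(2S,3R)-3-(hydroxymethyl)-7-methoxy-2-[3-methoxy-4-(triisopropylsilyloxy)phenyl]-2,3-dihydrobenzofuran-5-yl]-7-methoxybenzofuran-5-yl}propan-1-ol | COc1cc([C@H]2Oc3c(OC)cc(-c4cc5cc(CCCO)cc(OC)c5o4)cc3[C@@H]2CO)ccc1O[Si](C(C)C)(C(C)C)C(C)C | intermediate
15 | 4-{(2S,3R)-3-(hydroxymethyl)-5-[5-(3-hydroxypropyl)-7-methoxybenzofuran-2-yl]-7-methoxy-2,3-dihydrobenzofuran-2-yl}-2-methoxyphenol | COc1cc([C@H]2Oc3c(OC)cc(-c4cc5cc(CCCO)cc(OC)c5o4)cc3[C@@H]2CO)ccc1O | target

**Step count**

Total step count: 10.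
Longest linear sequence: 8 steps (steps 1, 2, 3, 4, 5, 6, 9, 10, from compound 1).

**Steps most likely to fail**

Step 3. Several processes may defeat it: sluggish oxypalladation by the weakly nucleophilic formyl-substituted phenol, beta-hydride elimination outrunning CO insertion, reduction of divalent palladium by CO, or poor facial selectivity. The fallback uses a known enantioselective dirhodium-carbenoid C–H insertion that builds the same ring from the ether side; it sets out from 2 and 3 and returns at 6. Styrene 2 is ozonised with NaBH4 work-up to [3-methoxy-4-(triisopropylsilyloxy)phenyl]methanol F1. F1 etherifies the acidic phenol of 3 under Mitsunobu conditions (PPh3, DIAD, THF) to 3-iodo-5-methoxy-4-{[3-methoxy-4-(triisopropylsilyloxy)phenyl]methoxy}benzaldehyde F2. Palladium-catalysed coupling of the aryl iodide with ethyl diazoacetate (Pd(PPh3)4, Et3N, Bu4NBr, MeCN) gives ethyl 2-diazo-2-(5-formyl-3-methoxy-2-{[3-methoxy-4-(triisopropylsilyloxy)phenyl]methoxy}phenyl)acetate F3. Rh2(R-PTTL)4, dirhodium tetrakis[N-phthaloyl-(R)-tert-leucinate] (or its mirror image, whichever sets C2 as S), inserts the carbenoid into the benzylic ether C–H to give ethyl (2S,3R)-cis-5-formyl-7-methoxy-2-[3-methoxy-4-(triisopropylsilyloxy)phenyl]-2,3-dihydrobenzofuran-3-carboxylate F4. NaBH4 in methanol reduces the aldehyde to ethyl (2S,3R)-cis-5-(hydroxymethyl)-7-methoxy-2-[3-methoxy-4-(triisopropylsilyloxy)phenyl]-2,3-dihydrobenzofuran-3-carboxylate F5. NaOMe added to the same flask epimerises C3 and exchanges the ester to give methyl (2S,3S)-trans-5-(hydroxymethyl)-7-methoxy-2-[3-methoxy-4-(triisopropylsilyloxy)phenyl]-2,3-dihydrobenzofuran-3-carboxylate F6. LiBH4 as in step 4 then converts F6 into diol 6.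

Step 9. The risks are oxidative homocoupling of alkyne 8, slow oxidative addition into the electron-rich iodophenoxide, and a coupling that stops at the alkynylphenol. The fallback separates coupling from ring closure and masks the phenol; it sets out from 8 and 12 and returns at 15. Compound 12 is silylated (TBSCl, imidazole, DMF) to tert-butyl{3-[4-(tert-butyldimethylsilyloxy)-3-iodo-5-methoxyphenyl]propoxy}dimethylsilane F7. Sonogashira coupling of F7 with 8 on the now neutral aryl iodide gives the isolated diarylalkyne {(2S,3R)-5-({2-(tert-butyldimethylsilyloxy)-5-[3-(tert-butyldimethylsilyloxy)propyl]-3-methoxyphenyl}ethynyl)-7-methoxy-2-[3-methoxy-4-(triisopropylsilyloxy)phenyl]-2,3-dihydrobenzofuran-3-yl}methanol F8. Excess TBAF in THF at 60 °C removes all three silyl groups and closes the liberated 2-alkynylphenoxide 5-endo-dig to the benzofuran, giving target 15 directly.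

Step 6. The risks are premature loss of the aryl silyl ether in carbonate/methanol and slow homologation of the electron-rich aldehyde. The fallback avoids the alkyne altogether; it sets out from 7 (with 12) and returns at 14. Wittig methylenation of 7 (Ph3PCH3Br, KOtBu, THF, excess ylide to allow for the free alcohol) gives {(2S,3R)-5-ethenyl-7-methoxy-2-[3-methoxy-4-(triisopropylsilyloxy)phenyl]-2,3-dihydrobenzofuran-3-yl}methanol F9. Heck coupling of F9 with iodophenol 12 under the conditions of step 2 gives (E)-2-(2-{(2S,3R)-3-(hydroxymethyl)-7-methoxy-2-[3-methoxy-4-(triisopropylsilyloxy)phenyl]-2,3-dihydrobenzofuran-5-yl}ethenyl)-4-(3-hydroxypropyl)-6-methoxyphenol F10. The known oxidative cyclisation of 2-hydroxystilbenes (PdCl2(MeCN)2, p-benzoquinone, THF, 60 °C; oxypalladation then beta-hydride elimination) closes the 2-arylbenzofuran 14.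

**Further compounds**

F1 | step 3 | [3-methoxy-4-(triisopropylsilyloxy)phenyl]methanol | COc1cc(CO)ccc1O[Si](C(C)C)(C(C)C)C(C)C
F2 | step 3 | 3-iodo-5-methoxy-4-{[3-methoxy-4-(triisopropylsilyloxy)phenyl]methoxy}benzaldehyde | COc1cc(C=O)cc(I)c1OCc1ccc(O[Si](C(C)C)(C(C)C)C(C)C)c(OC)c1
F3 | step 3 | ethyl 2-diazo-2-(5-formyl-3-methoxy-2-{[3-methoxy-4-(triisopropylsilyloxy)phenyl]methoxy}phenyl)acetate | CCOC(=O)C(=[N+]=[N-])c1cc(C=O)cc(OC)c1OCc1ccc(O[Si](C(C)C)(C(C)C)C(C)C)c(OC)c1
F4 | step 3 | ethyl (2S,3R)-cis-5-formyl-7-methoxy-2-[3-methoxy-4-(triisopropylsilyloxy)phenyl]-2,3-dihydrobenzofuran-3-carboxylate | COc1cc([C@H]2Oc3c(OC)cc(C=O)cc3[C@H]2C(=O)OCC)ccc1O[Si](C(C)C)(C(C)C)C(C)C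
F5 | step 3 | ethyl (2S,3R)-cis-5-(hydroxymethyl)-7-methoxy-2-[3-methoxy-4-(triisopropylsilyloxy)phenyl]-2,3-dihydrobenzofuran-3-carboxylate | COc1cc([C@H]2Oc3c(OC)cc(CO)cc3[C@H]2C(=O)OCC)ccc1O[Si](C(C)C)(C(C)C)C(C)C
F6 | step 3 | methyl (2S,3S)-trans-5-(hydroxymethyl)-7-methoxy-2-[3-methoxy-4-(triisopropylsilyloxy)phenyl]-2,3-dihydrobenzofuran-3-carboxylate | COc1cc([C@H]2Oc3c(OC)cc(CO)cc3[C@@H]2C(=O)OC)ccc1O[Si](C(C)C)(C(C)C)C(C)C
F7 | step 9 | tert-butyl{3-[4-(tert-butyldimethylsilyloxy)-3-iodo-5-methoxyphenyl]propoxy}dimethylsilane | COc1cc(CCCO[Si](C)(C)C(C)(C)C)cc(I)c1O[Si](C)(C)C(C)(C)C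
F8 | step 9 | {(2S,3R)-5-({2-(tert-butyldimethylsilyloxy)-5-[3-(tert-butyldimethylsilyloxy)propyl]-3-methoxyphenyl}ethynyl)-7-methoxy-2-[3-methoxy-4-(triisopropylsilyloxy)phenyl]-2,3-dihydrobenzofuran-3-yl}methanol | COc1cc([C@H]2Oc3c(OC)cc(C#Cc4cc(CCCO[Si](C)(C)C(C)(C)C)cc(OC)c4O[Si](C)(C)C(C)(C)C)cc3[C@@H]2CO)ccc1O[Si](C(C)C)(C(C)C)C(C)C
F9 | step 6 | {(2S,3R)-5-ethenyl-7-methoxy-2-[3-methoxy-4-(triisopropylsilyloxy)phenyl]-2,3-dihydrobenzofuran-3-yl}methanol | COc1cc([C@H]2Oc3c(OC)cc(C=C)cc3[C@@H]2CO)ccc1O[Si](C(C)C)(C(C)C)C(C)C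
F10 | step 6 | (E)-2-(2-{(2S,3R)-3-(hydroxymethyl)-7-methoxy-2-[3-methoxy-4-(triisopropylsilyloxy)phenyl]-2,3-dihydrobenzofuran-5-yl}ethenyl)-4-(3-hydroxypropyl)-6-methoxyphenol | COc1cc([C@H]2Oc3c(OC)cc(/C=C/c4cc(CCCO)cc(OC)c4O)cc3[C@@H]2CO)ccc1O[Si](C(C)C)(C(C)C)C(C)C
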